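The cyclohexene is numbered from the acetoxy carbon C1 through carbinols C2 and C3 and the alkene C4=C5 to the benzoyloxy carbon C6, with C7 the exocyclic CH2. It is disconnected at C3–C4 and C5–C6 into (1E,3E)-1,4-diacetoxybuta-1,3-diene and 2-bromoacrolein. The feature exploited is that the C3 and C6 oxygens share one face, para across C4=C5, while the C1/C2 cis-diol occupies the other. One catalytic, enantioselective, endo-selective Diels–Alder reaction closes the carbocycle and sets C3, C5 and C6. The bromine on quaternary C5 is a latent C4=C5 alkene, the formyl carbon becomes C7, and anti dihydroxylation relays C1 and C2. The precursor is the symmetrical commercial diene plus freshly made bromoacrolein.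

Key step: step 2

Assumption: the (S)-configured oxazaborolidinium is assumed, from the formyl C–H···O binding model for 2-substituted acroleins, to open the dienophile face that gives the R configuration at the quaternary carbon. This sense of induction is a prediction for this diene; if the first run shows the opposite sense, the catalyst from (R)-diphenylprolinol is used with no other change.

Convention: target numbering is used for all intermediates. β is the ring face of the C1/C2 oxygens and α the face of the C3/C6 oxygens. The supplied structures were checked against the target and needed no correction.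

Step 1
Reactants: 1 acrolein
Product: 3 2-bromoacrolein, via 2,3-dibromopropanal 2 (not isolated)
Conditions: Br2 (1.0 equiv), CH2Cl2, −78 °C; then Et3N (1.0 equiv), −78 → 0 °C; used freshly distilled
Reagents that add atoms: bromine, BrBr
Why: Electrophilic addition of bromine to the C=C bond followed by base-induced loss of HBr through the acidic α-hydrogen (bromination–dehydrobromination) is the standard preparation of this dienophile.

Step 2
Reactants: 3 2-bromoacrolein; 4 (1E,3E)-1,4-diacetoxybuta-1,3-diene
Product: 5 (1R,4R,6R)-6-bromo-6-formylcyclohex-2-ene-1,4-diyl diacetate (endo adduct: 3α,6α-diacetoxy; 5α-formyl; 5β-bromo; C1=C2)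
Conditions: (S)-tetrahydro-1-(2-methylphenyl)-3,3-diphenyl-1H,3H-pyrrolo[1,2-c][1,3,2]oxazaborole (20 mol%), Tf2NH (18 mol%), 3 (1.5 equiv), CH2Cl2, −78 → −20 °C
Reagents that add atoms: none
Why: Proposed new method: the N-protonated oxazaborolidine binds the formyl oxygen of 3 syn to the formyl hydrogen, lowers the LUMO and screens one face of the C=C bond, and diene 4 then adds through a concerted, asynchronous, suprafacial [4+2] transition state in which the bond from the unsubstituted dienophile carbon (C4–C3) is the more advanced. The closest known reaction types are the oxazaborolidinium-catalysed enantioselective Diels–Alder reactions of 2-bromoacrolein with simple 1,3-dienes and the thermal cycloadditions of 4 with acrylates; their combination on a 1,4-diacyloxydiene is, to present knowledge, without example. The single carbocycle closes in the [4+2] mode from the s-cis diene by simultaneous formation of C3–C4 and C5–C6. C5 is controlled by the catalyst, which should leave open the face of 3 on which Br, CHO and CH2 run clockwise (giving 5R), whereas C3 and C6 are controlled by the (E,E) geometry, which forces the two acetoxy groups cis, together with the endo placement of the bound formyl group, which puts CHO on their face and Br on the other. The step needs enantiofacial and endo selectivity: the first rests on the rigid two-point binding of the aldehyde, the second on secondary overlap of the activated C=O with the diene and on the absence, in an acyclic diene, of the bridge that drives 2-substituted acroleins exo with cyclopentadiene. Regioselectivity is not an issue because 4 is C2-symmetric in its reactive conformation.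

Step 3
Reactants: 5 endo adduct
Product: 6 3α,6α-diacetoxy-5β-bromo-5α-formylcyclohexane-1β,2β-diol
Conditions: OsO4 (2 mol%), NMO (1.5 equiv), citric acid (1 equiv), tBuOH/H2O 1:1, 23 °C
Reagents that add atoms: osmium tetroxide, O=[Os](=O)(=O)=O (transfers both oxygen atoms); N-methylmorpholine N-oxide, C[N+]1([O-])CCOCC1 (restores the oxo ligands, terminal oxygen source)
Why: Catalytic OsO4/NMO syn-dihydroxylation should take place on the face of C1=C2 anti to both allylic acetoxy groups (allylic-oxygen anti rule, as in dihydroxylations of acrylate adducts of the same diene), setting C1 and C2 on the β face, while citric acid keeps the medium weakly acidic so that the amine by-product cannot dehydrobrominate the aldehyde or move the acetates.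

Step 4
Reactants: 6 bromo aldehyde diol
Product: 7 3α,6α-diacetoxy-5β-bromo-5α-formyl-1β,2β-(isopropylidenedioxy)cyclohexane
Conditions: 2-methoxypropene (2 equiv), PPTS (5 mol%), CH2Cl2, 0 °C
Reagents that add atoms: 2-methoxypropene, COC(C)=C
Why: Acid-catalysed ketalisation of the cis-1,2-diol with the enol ether gives the cis-fused dioxolane (acetonide formation), and the hindered, electron-poor, non-enolisable aldehyde should not acetalise under these methanol-poor conditions.

Step 5
Reactants: 7 bromo aldehyde acetonide
Product: 8 3α,6α-diacetoxy-1β,2β-(isopropylidenedioxy)cyclohex-4-ene-5-carbaldehyde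
Conditions: DBU (1.5 equiv), PhMe, 0 → 23 °C
Reagents that add atoms: none
Why: E2 dehydrobromination should give only the C4=C5 enal, because the β-bromine on C5 has an anti-periplanar hydrogen at C4 (the α one) whereas the C6 hydrogen is syn to it, and the quaternary centre has by now served its purpose of blocking acetate loss.

Step 6
Reactants: 8 enal
Product: 10 5-(hydroxymethyl)-1β,2β-(isopropylidenedioxy)cyclohex-4-ene-3α,6α-diol, via diacetoxy allylic alcohol 9 (not isolated)
Conditions: NaBH4, CeCl3·7H2O, MeOH, −40 °C; then K2CO3 (0.3 equiv), 23 °C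
Reagents that add atoms: none
Why: Luche reduction delivers hydride 1,2 to the enal, and base-catalysed transesterification in the same methanol then removes both acetates without touching the acetonide or any stereocentre.

Step 7
Reactants: 10 triol acetonide
Product: 12 3α-(tert-butyldimethylsilyloxy)-6α,7-O-(di-tert-butylsilanediyl) acetonide, via C3-hydroxy silylene 11 (not isolated)
Conditions: tBu2Si(OTf)2 (1.05 equiv), 2,6-lutidine, CH2Cl2, −40 → 0 °C; then TBSOTf (1.3 equiv), 0 °C
Reagents that add atoms: di-tert-butylsilyl bis(trifluoromethanesulfonate), CC(C)(C)[Si](OS(=O)(=O)C(F)(F)F)(OS(=O)(=O)C(F)(F)F)C(C)(C)C; tert-butyldimethylsilyl trifluoromethanesulfonate, CC(C)(C)[Si](C)(C)OS(=O)(=O)C(F)(F)F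
Why: The bis-triflate bridges the only 1,3-diol (primary O7 and neighbouring O6) as a six-membered silylene, which leaves the C3 hydroxyl alone to be silylated in the same flask (the silylene-then-silyl-ether sequence used to single out the 2'-hydroxyl of ribonucleosides).

Step 8
Reactants: 12 silylene TBS ether
Product: 13 3α-(tert-butyldimethylsilyloxy)-5-(hydroxymethyl)-1β,2β-(isopropylidenedioxy)cyclohex-4-en-6α-ol
Conditions: HF·pyridine, pyridine, THF, 0 °C
Reagents that add atoms: none
Why: Buffered fluoride cleaves the dialkoxysilane bridge much faster than a secondary trialkylsilyl ether (selective silylene removal as practised on 3',5'-O-silylene-2'-O-TBS nucleosides), and the acetonide is inert to it.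

Step 9
Reactants: 13 C6/C7 diol; 14 benzoyl chloride
Product: 15 6α-benzoyloxy-5-(benzoyloxymethyl)-3α-(tert-butyldimethylsilyloxy)-1β,2β-(isopropylidenedioxy)cyclohex-4-ene
Conditions: BzCl (3 equiv), pyridine, DMAP (cat.), CH2Cl2, 0 → 23 °C
Reagents that add atoms: benzoyl chloride, O=C(Cl)c1ccccc1
Why: DMAP-catalysed acylation of the primary and the secondary allylic hydroxyl with excess acid chloride installs both benzoates of the target, with silyl ether and ketal stable to pyridine.

Step 10
Reactants: 15 dibenzoate
Product: 16 6α-benzoyloxy-5-(benzoyloxymethyl)cyclohex-4-ene-1β,2β,3α-triol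
Conditions: TFA/H2O 9:1, 0 °C
Reagents that add atoms: none
Why: Aqueous trifluoroacetic acid hydrolyses the isopropylidene ketal and solvolyses the secondary silyl ether in one acidic operation, under which benzoates neither cleave nor readily migrate.

Step 11
Reactants: 16 triol dibenzoate; 17 trimethyl orthoacetate
Product: 19 target (1S,2S,3R,6S)-1-acetoxy-6-benzoyloxy-5-(benzoyloxymethyl)cyclohex-4-ene-2,3-diol, via cyclic orthoacetate 18 (not isolated)
Conditions: MeC(OMe)3 (1.5 equiv), PPTS (cat.), CH2Cl2, 23 °C; then AcOH/H2O 4:1, 0 → 23 °C
Reagents that add atoms: trimethyl orthoacetate, COC(C)(OC)OC; water, O (supplies the acetate carbonyl oxygen)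
Why: Acid-catalysed orthoester exchange engages the cis C1/C2 diol as a five-membered cyclic orthoacetate (as in 2-O-acylation of 2,3-cis/3,4-trans pyranoside triols), and mild aqueous acid opens it with cleavage of the bond to the equatorial oxygen, which should leave the acetate on axial O1 and the hydroxyl on O2 in the half-chair that keeps the C6 benzoate pseudoaxial to avoid allylic 1,2-strain.

Compound list
1 | acrolein (prop-2-enal) | C=CC=O | starting material
2 | 2,3-dibromopropanal (racemic) | O=CC(Br)CBr | intermediate
3 | 2-bromoacrolein (2-bromoprop-2-enal) | C=C(Br)C=O | intermediate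
4 | (1E,3E)-1,4-diacetoxybuta-1,3-diene | CC(=O)O/C=C/C=C/OC(C)=O | starting material
5 | (1R,4R,6R)-6-bromo-6-formylcyclohex-2-ene-1,4-diyl diacetate; both acetoxy groups and CHO on the α face, Br on the β face | C1=C[C@H](OC(C)=O)C[C@](Br)(C=O)[C@@H]1OC(C)=O | intermediate
6 | 3α,6α-diacetoxy-5β-bromo-5α-formylcyclohexane-1β,2β-diol | O[C@H]1[C@@H](O)[C@H](OC(C)=O)C[C@](Br)(C=O)[C@@H]1OC(C)=O | intermediate
7 | 1β,2β-O-isopropylidene derivative of 6 | CC1(C)O[C@H]2[C@@H](O1)[C@H](OC(C)=O)C[C@](Br)(C=O)[C@@H]2OC(C)=O | intermediate
8 | 3α,6α-diacetoxy-1β,2β-(isopropylidenedioxy)cyclohex-4-ene-5-carbaldehyde | CC1(C)O[C@H]2[C@@H](O1)[C@H](OC(C)=O)C=C(C=O)[C@@H]2OC(C)=O | intermediate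
9 | 3α,6α-diacetoxy-5-(hydroxymethyl)-1β,2β-(isopropylidenedioxy)cyclohex-4-ene | CC1(C)O[C@H]2[C@@H](O1)[C@H](OC(C)=O)C=C(CO)[C@@H]2OC(C)=O | intermediate
10 | 5-(hydroxymethyl)-1β,2β-(isopropylidenedioxy)cyclohex-4-ene-3α,6α-diol | CC1(C)O[C@H]2[C@@H](O1)[C@H](O)C=C(CO)[C@@H]2O | intermediate
11 | 6α,7-O-(di-tert-butylsilanediyl) derivative of 10, 3α-OH free | CC1(C)O[C@H]2[C@@H](O1)[C@H](O)C=C(CO[Si](C(C)(C)C)(C(C)(C)C)O3)[C@@H]23 | intermediate
12 | 3α-O-TBS ether of 11 | CC1(C)O[C@H]2[C@@H](O1)[C@H](O[Si](C)(C)C(C)(C)C)C=C(CO[Si](C(C)(C)C)(C(C)(C)C)O3)[C@@H]23 | intermediate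
13 | 3α-(tert-butyldimethylsilyloxy)-5-(hydroxymethyl)-1β,2β-(isopropylidenedioxy)cyclohex-4-en-6α-ol | CC1(C)O[C@H]2[C@@H](O1)[C@H](O[Si](C)(C)C(C)(C)C)C=C(CO)[C@@H]2O | intermediate
14 | benzoyl chloride | O=C(Cl)c1ccccc1 | starting material
15 | 6α-O,7-O-dibenzoate of 13 | CC1(C)O[C@H]2[C@@H](O1)[C@H](O[Si](C)(C)C(C)(C)C)C=C(COC(=O)c3ccccc3)[C@@H]2OC(=O)c2ccccc2 | intermediate
16 | 6α-benzoyloxy-5-(benzoyloxymethyl)cyclohex-4-ene-1β,2β,3α-triol | O[C@H]1[C@@H](O)[C@H](O)C=C(COC(=O)c2ccccc2)[C@@H]1OC(=O)c1ccccc1 | intermediate
17 | trimethyl orthoacetate | COC(C)(OC)OC | starting material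
18 | 1β,2β-O-(1-methoxyethylidene) cyclic orthoacetate of 16 (both epimers at the orthoester carbon) | COC1(C)O[C@H]2[C@@H](O1)[C@H](O)C=C(COC(=O)c3ccccc3)[C@@H]2OC(=O)c2ccccc2 | intermediate
19 | (1S,2S,3R,6S)-1-acetoxy-6-benzoyloxy-5-(benzoyloxymethyl)cyclohex-4-ene-2,3-diol | CC(=O)O[C@H]1[C@@H](O)[C@H](O)C=C(COC(=O)c2ccccc2)[C@@H]1OC(=O)c1ccccc1 | target

Total step count: 11. Longest linear sequence: 11 steps (1 → 19); diene 4 enters at step 2.

Steps most likely to fail

Step 2. The acetate carbonyls of the diene may sequester the cationic boron Lewis acid, or the modestly reactive diene may oligomerise before it cycloadds, so that conversion, endo preference or enantiofacial control collapses. The fallback sets out from 3 and 4 and returns at 5. The two are heated without catalyst (PhMe, BHT, sealed vessel, 60–80 °C), a thermal [4+2] reaction of the kind established for this diene with acrylic dienophiles. This should give the endo adduct as a racemate, that is 5 together with its mirror-image (1S,4S,6S)-adduct F1. After chromatographic removal of any exo isomer, the racemate is resolved by preparative HPLC on a chiral stationary phase (cellulose tris(3,5-dimethylphenylcarbamate), hexane/2-propanol), and 5 enters step 3 unchanged.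

Step 5. DBU may, besides removing HBr, enolise the product enal at C3 (vinylogous deprotonation), with loss of the C6 acetate and drift toward aromatic aldehydes; the anti elimination may also be slow for conformational reasons and demand forcing conditions that favour this decay. The fallback sets out from 7 and returns at 10. The formyl group is first raised to the ester level, whose enoate is far less C–H acidic. Pinnick oxidation of 7 (NaClO2, NaH2PO4, 2-methyl-2-butene, tBuOH/H2O) should give the bromo acid F2. TMSCHN2 (PhMe/MeOH, 0 °C) gives the methyl ester F3. DBU (PhMe, 23–60 °C) effects the same anti elimination to the enoate F4. Excess DIBAL-H (CH2Cl2, −78 → 0 °C) then reduces the ester to the C7 carbinol and cleaves both acetates, giving triol 10, from which step 7 continues.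

Step 11. The orthoester may open with poor regiocontrol, the acetyl group may drift from O1 to O2 during hydrolysis, or O3 may be partly acetylated through an acyclic mixed orthoester. The fallback sets out from 16 and returns at 19, and fixes the regiochemistry by relative configuration instead of conformation. Triol 16 is treated with 1,3-dichloro-1,1,3,3-tetraisopropyldisiloxane (imidazole, DMF, 0 °C), which bridges the trans-diequatorial C2/C3 diol in preference to the cis pair (as on 3,4-trans/2,3-cis pyranoside triols), to give the C2/C3 disiloxanediyl ether F5. Ac2O/pyridine/DMAP acetylates the remaining C1 hydroxyl to the acetate F6. HF·pyridine (THF/pyridine, 0 °C), a non-basic fluoride source that should not promote acyl migration, then releases 19.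

Further compounds
F1 | step 2 | (1S,4S,6S)-6-bromo-6-formylcyclohex-2-ene-1,4-diyl diacetate (enantiomer of 5) | C1=C[C@@H](OC(C)=O)C[C@@](Br)(C=O)[C@H]1OC(C)=O
F2 | step 5 | 3α,6α-diacetoxy-5β-bromo-1β,2β-(isopropylidenedioxy)cyclohexane-5α-carboxylic acid | CC1(C)O[C@H]2[C@@H](O1)[C@H](OC(C)=O)C[C@](Br)(C(=O)O)[C@@H]2OC(C)=O
F3 | step 5 | methyl ester of F2 | CC1(C)O[C@H]2[C@@H](O1)[C@H](OC(C)=O)C[C@](Br)(C(=O)OC)[C@@H]2OC(C)=O
F4 | step 5 | methyl 3α,6α-diacetoxy-1β,2β-(isopropylidenedioxy)cyclohex-4-ene-5-carboxylate | CC1(C)O[C@H]2[C@@H](O1)[C@H](OC(C)=O)C=C(C(=O)OC)[C@@H]2OC(C)=O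
F5 | step 11 | 2β,3α-O-(1,1,3,3-tetraisopropyldisiloxane-1,3-diyl) derivative of 16, 1β-OH free | O[C@H]1[C@@H](O[Si](C(C)C)(C(C)C)O[Si](C(C)C)(C(C)C)O2)[C@H]2C=C(COC(=O)c3ccccc3)[C@@H]1OC(=O)c1ccccc1
F6 | step 11 | 1β-O-acetate of F5 | CC(=O)O[C@H]1[C@@H](O[Si](C(C)C)(C(C)C)O[Si](C(C)C)(C(C)C)O2)[C@H]2C=C(COC(=O)c3ccccc3)[C@@H]1OC(=O)c1ccccc1
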